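The readings are simulated with made-up constants, noise included.

If a fixed amount of a catalyst charge is taken at the start, the catalyst at work is the charge minus that amount.

| flask | substrate | free catalyst | time |
|---|---|---|---|
| south-east | 0.800 M | 0.0160 M |  |
| south | 0.400 M | 0.0160 M |  |
| west | 0.800 M | 0.0240 M |  |
| north | 1.60 M | 0.0160 M |  |
| north-west | 2.40 M | 0.00800 M | 8.5 h |

- south-east run (time / h: [product] / M): 0.34: 0.043; 0.54: 0.069; 0.85: 0.079; 1.4: 0.125; 2.1: 0.163; 3.4: 0.229; 5.4: 0.261; 8.5: 0.283
- south run (time / h: [product] / M): 0.34: 0.020; 0.54: 0.025; 0.85: 0.049; 1.4: 0.062; 2.1: 0.092; 3.4: 0.107; 5.4: 0.132; 8.5: 0.137
- west run (time / h: [product] / M): 0.34: 0.056; 0.54: 0.089; 0.85: 0.137; 1.4: 0.184; 2.1: 0.226; 3.4: 0.277; 5.4: 0.275; 8.5: 0.286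
- north run (time / h: [product] / M): 0.34: 0.068; 0.54: 0.106; 0.85: 0.148; 1.4: 0.224; 2.1: 0.299; 3.4: 0.414; 5.4: 0.510; 8.5: 0.560

(scatter of a reading: 0.006 M)

- Overall: substrate -> product, with free catalyst as catalyst.
- Constant volume, constant temperature.
- What is held in complexes is read along with the free species.
- An order is taken over about fifteen percent of the charge, up and down.

* the exponent of [substrate] in the starting rate at the charge of the south-east run (at the point where two percent of the substrate have become product) (one fixed amount of product, the same in the runs compared)
* the exponent of [free catalyst] in the starting rate at the charge of the south-east run (at the point where two percent of the substrate have become product)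
* product in the north-west run at 8.5 h, as a share of the substrate charged
* which of these the readings show (the catalyst rests as a dimer / a little impurity takes part of the catalyst at once / the substrate kills the catalyst / nothing beyond the main steps / the catalyst dies in pairs / the product ties up the catalyst)

The last row of the table comes first. At 8.5 h the south-east run holds 35.4% of its substrate charge as product and the west run holds 35.7%, with 1.50 times the catalyst. So the end share is frozen at the west reading, and each curve can be read as an approach to it.

The row at 1.4 h then gives each run a reading of an approach constant, a pseudo-first-order constant: minus the log of the fraction of the end share still to come, over the time. South reads 0.406 h⁻¹, south-east 0.410 h⁻¹, north 0.355 h⁻¹ and west 0.736 h⁻¹.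

West over south-east is 1.79, more than the charge ratio. If the constant follows the catalyst at work, the part of the south-east catalyst charge taken at once reads 37.1%: the lost share.

Is that amount fixed? Tied to the substrate charge, it would give the south run 3.15 times the working catalyst of the north run, but the south constant stands at 1.14 times the north one. My reckoning therefore keeps one fixed amount, an impurity.

The catalyst order at the south-east charge is then one over the share still working there, 1.59. South against north gives a substrate order of 0.903. For the north-west run, the north constant scaled by the working catalyst, 0.206 of the north amount, gives 16.5% product.

The forecast gives a substrate order of 0.86, a catalyst order of 1.15, 16% product in the north-west run and "a little impurity takes part of the catalyst at once", on the ground “A poison arriving with the substrate, about 0.25% of the charge, fits”. Its loss is tied to the substrate charge and mine is one fixed amount, and its catalyst order differs from my 1.59.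

The simulation gives a substrate order of 0.93, a catalyst order of 1.6, 16.5% product in the north-west run and "a little impurity takes part of the catalyst at once"; the catalyst order is 1.37 times the forecast's.

    free catalyst + substrate ⇌ catalyst-substrate complex, settled at all times (0.1830 M⁻¹)
    catalyst-substrate complex ⇌ product + free catalyst (91.44 h⁻¹, 29.52 M⁻¹ h⁻¹)
    free catalyst + impurity → spent catalyst

Without the step from free catalyst and impurity to spent catalyst, the readings move by 6.7 in units of the scatter, root mean square. In the north-west run the same amount, as read from the lost share, is 74.1% of the catalyst charge, which leaves a quarter at work, and 16.5% of the substrate charged is product at 8.5 h.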